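**Retrosynthetic overview**
- The dihydropyranone is opened at O1–C6 to a δ-hydroxy-β-enaminone, which is the reductively opened (N–O) form of a 3-methyl-5-(2-hydroxyalkyl)isoxazole, a masked 1,3-diketone.
- The isoxazole comes from a [3+2] cycloaddition of acetonitrile oxide with the terminal alkyne of a homopropargylic alcohol; this is the key step and makes the C4–C5 bond and the C4–O bond of the future ring.
- The alkynol comes from acetylide opening of a terminal epoxide, made from the chlorohydrin of (R)-epichlorohydrin and erucylmagnesium bromide.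
- The only stereocentre is bought in (R)-epichlorohydrin and never reacts; the Z-alkene is bought in erucyl alcohol.
- Ring order: isoxazole first (cycloaddition), then the dihydropyranone in the last step at the expense of the isoxazole.

Assumption: the target is (2R)-6-methyl-2-[(14Z)-tricos-14-en-1-yl]-2,3-dihydro-4H-pyran-4-one (the [C@@H] centre is R by CIP analysis), and erucyl alcohol is bought as the pure Z isomer.

**Step 1**
Reactants: 1 (13Z)-docos-13-en-1-ol (erucyl alcohol)
Product: 2 (13Z)-1-bromodocos-13-ene (erucyl bromide)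
Conditions: CBr4 (1.2 equiv), PPh3 (1.25 equiv), CH2Cl2, 0 °C → rt
Reagents that add atoms: carbon tetrabromide, BrC(Br)(Br)Br
Why: Appel bromination replaces the primary OH by SN2 displacement of the oxyphosphonium under neutral conditions, leaving the remote Z-alkene untouched (no stereocentre involved).

**Step 2**
Reactants: 2 (13Z)-1-bromodocos-13-ene (1.3 equiv); 3 (R)-epichlorohydrin (1.0 equiv)
Product: 5 (2R,16Z)-1-chloropentacos-16-en-2-ol, via erucylmagnesium bromide 4 (not isolated)
Conditions: Mg, THF, 45 °C; then CuI (10 mol%), 3, THF, −40 → −20 °C; cold 1 M HCl quench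
Reagents that add atoms: none
Why: Grignard formation followed by copper(I)-catalysed SN2 opening of the epoxide at its unsubstituted CH2 (faster than chloride displacement at −40 °C) joins the C22 chain to the C3 unit, and the purchased stereocentre of 3 is not a reacting centre, so it is carried over as (2R).

**Step 3**
Reactants: 5 (2R,16Z)-1-chloropentacos-16-en-2-ol
Product: 7 (4R,18Z)-heptacos-18-en-1-yn-4-ol, via terminal epoxide 6 (not isolated)
Conditions: LiC≡CH·H2NCH2CH2NH2 (3.5 equiv), DMSO/THF (1:1), 0 °C → rt, 14 h; ice/1 M HCl quench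
Reagents that add atoms: lithium acetylide ethylenediamine complex, [Li+].[C-]#C.NCCN
Why: The first equivalent of acetylide deprotonates the chlorohydrin, which closes by intramolecular Williamson SN2 at CH2Cl to epoxide 6, and further acetylide opens 6 at its CH2 terminus (SN2 epoxide alkynylation), so the carbinol C–O bond is never broken and the centre stays (R).

**Step 4**
Reactants: 7 (4R,18Z)-heptacos-18-en-1-yn-4-ol
Product: 8 (2R,16Z)-1-(3-methyl-1,2-oxazol-5-yl)pentacos-16-en-2-ol
Conditions: MeCH=NOH (3 equiv), NCS (3 equiv), pyridine (cat.), CHCl3, 0 °C → rt, 1 h; then 7, Et3N (3.3 equiv, syringe pump, 8 h), CHCl3, rt → 40 °C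
Reagents that add atoms: acetaldoxime, CC=NO
Why: Huisgen 1,3-dipolar [3+2] cycloaddition of acetonitrile oxide generated in situ gives the 3,5-disubstituted isoxazole regioselectively at the terminal alkyne, which is clearly more reactive than the unactivated internal Z-alkene, while slow base addition suppresses furoxan dimerisation and the carbinol centre is untouched.

**Step 5**
Reactants: 8 (2R,16Z)-1-(3-methyl-1,2-oxazol-5-yl)pentacos-16-en-2-ol
Product: 10 (2R)-6-methyl-2-[(14Z)-tricos-14-en-1-yl]-2,3-dihydro-4H-pyran-4-one, via enaminone 9 (not isolated)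
Conditions: Mo(CO)6 (1.0 equiv), MeCN/H2O/THF (10:1:3), 80 °C, 3 h; then 2 M aq HCl, rt, 2 h
Reagents that add atoms: none
Why: Mo(CO)6/H2O cleaves the isoxazole N–O bond reductively without reducing the alkene to give the Z-enaminone, and acid then drives cyclocondensation (addition–elimination of the δ-hydroxyl onto the vinylogous amide with loss of ammonia) to the cyclic vinylogous ester; the C2–O bond is retained, so the (R) centre is conserved.

**Compound list**
1 | (13Z)-docos-13-en-1-ol (erucyl alcohol) | CCCCCCCC/C=C\CCCCCCCCCCCCO | starting material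
2 | (13Z)-1-bromodocos-13-ene (erucyl bromide) | CCCCCCCC/C=C\CCCCCCCCCCCCBr | intermediate
3 | (R)-epichlorohydrin, (2R)-2-(chloromethyl)oxirane | ClC[C@H]1CO1 | starting material
4 | [(13Z)-docos-13-en-1-yl]magnesium bromide (erucylmagnesium bromide) | CCCCCCCC/C=C\CCCCCCCCCCCC[Mg]Br | intermediate
5 | (2R,16Z)-1-chloropentacos-16-en-2-ol | CCCCCCCC/C=C\CCCCCCCCCCCCC[C@@H](O)CCl | intermediate
6 | (2R)-2-[(14Z)-tricos-14-en-1-yl]oxirane | CCCCCCCC/C=C\CCCCCCCCCCCCC[C@@H]1CO1 | intermediate
7 | (4R,18Z)-heptacos-18-en-1-yn-4-ol | CCCCCCCC/C=C\CCCCCCCCCCCCC[C@@H](O)CC#C | intermediate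
8 | (2R,16Z)-1-(3-methyl-1,2-oxazol-5-yl)pentacos-16-en-2-ol | CCCCCCCC/C=C\CCCCCCCCCCCCC[C@@H](O)Cc1cc(C)no1 | intermediate
9 | (2Z,6R,20Z)-2-amino-6-hydroxynonacosa-2,20-dien-4-one | CCCCCCCC/C=C\CCCCCCCCCCCCC[C@@H](O)CC(=O)/C=C(/C)N | intermediate
10 | (2R)-6-methyl-2-[(14Z)-tricos-14-en-1-yl]-2,3-dihydro-4H-pyran-4-one | CCCCCCCC/C=C\CCCCCCCCCCCCC[C@@H]1CC(=O)C=C(C)O1 | target

**Totals**
Total step count: 5. Longest linear sequence: 5 steps (1 → 2 → 5 → 7 → 8 → 10).

**Three steps most likely to fail**

Step 3 (one-pot ring closure and alkynylation of the chlorohydrin). The risks are poor solubility of the C25 chain in DMSO, stalling at the epoxide, and base-induced alkyne isomerisation. The fallback sets out from 5 and comes back at 7. Compound 5 is closed with powdered NaOH in Et2O and epoxide 6 is isolated. Epoxide 6 is then opened with lithium (trimethylsilyl)acetylide activated by BF3·OEt2 in THF at −78 °C (Lewis-acid-mediated alkynylation in a fully solubilising, weakly basic medium) to give (4R,18Z)-1-(trimethylsilyl)heptacos-18-en-1-yn-4-ol F1. The silyl group is removed with K2CO3 in MeOH/THF to give 7.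

Step 4 (nitrile oxide cycloaddition). The risks are competing addition of the dipole to the Z-alkene when excess dipole is needed, and furoxan formation. The fallback moves the cycloaddition ahead of the olefinic chain; it sets out from 4 (made from 2 as in step 2) and comes back at 8. (S)-epichlorohydrin F2 is bought; the enantiomer is needed because the two CH2 termini exchange roles. It is opened with lithium (trimethylsilyl)acetylide/BF3·OEt2 at −78 °C to (2S)-1-chloro-5-(trimethylsilyl)pent-4-yn-2-ol F3. K2CO3/MeOH removes the silyl group and closes the ring to (2S)-2-(prop-2-yn-1-yl)oxirane F4, which is kept in solution because it is volatile. Acetonitrile oxide cycloaddition under the step 4 conditions, now with no competing alkene, gives 3-methyl-5-{[(2S)-oxiran-2-yl]methyl}-1,2-oxazole F5. CuI-catalysed opening of F5 with 4 at −40 °C delivers 8.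

Step 5 (N–O cleavage and cyclisation). The risks are Z/E isomerisation of the alkene by molybdenum species, dehydration of the β-hydroxy ketone, and acid-induced retro-oxa-Michael erosion of the C2 centre. The fallback sets out from 7 and comes back at 10. Double deprotonation of 7 (n-BuLi, 2.2 equiv, THF, −78 °C) and acylation of the acetylide with N-methoxy-N-methylacetamide gives (6R,20Z)-6-hydroxynonacos-20-en-3-yn-2-one F6. F6 is cycloisomerised 6-endo-dig (intramolecular oxa-Michael) with catalytic Ph3PAuCl/AgOTf in CH2Cl2 at rt to 10, with no reductant and no aqueous acid.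

**Further compounds**
F1 | step 3 | (4R,18Z)-1-(trimethylsilyl)heptacos-18-en-1-yn-4-ol | CCCCCCCC/C=C\CCCCCCCCCCCCC[C@@H](O)CC#C[Si](C)(C)C
F2 | step 4 | (S)-epichlorohydrin (purchased) | ClC[C@@H]1CO1
F3 | step 4 | (2S)-1-chloro-5-(trimethylsilyl)pent-4-yn-2-ol | ClC[C@@H](O)CC#C[Si](C)(C)C
F4 | step 4 | (2S)-2-(prop-2-yn-1-yl)oxirane | C#CC[C@H]1CO1
F5 | step 4 | 3-methyl-5-{[(2S)-oxiran-2-yl]methyl}-1,2-oxazole | Cc1cc(C[C@H]2CO2)on1
F6 | step 5 | (6R,20Z)-6-hydroxynonacos-20-en-3-yn-2-one | CCCCCCCC/C=C\CCCCCCCCCCCCC[C@@H](O)CC#CC(C)=O
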